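All constants come from no measurement; the result is computed.

The ratio to carry here is the constant of substrate + reagent over that of substrate + first product, 6.5 L mol⁻¹ s⁻¹ over 12 L mol⁻¹ s⁻¹.

    first product → over-reaction product (k1 = 1.3 × 10⁻⁵ s⁻¹)
    reagent + first product → bis adduct (k2 = 0.22 L mol⁻¹ s⁻¹)
    2 reagent → homo dimer (k3 = 0.14 L mol⁻¹ s⁻¹)
    substrate + first product → side product (k4 = 12 L mol⁻¹ s⁻¹)
    reagent + bis adduct → triple product (k5 = 5.3 L mol⁻¹ s⁻¹)
    substrate + reagent → first product (k6 = 6.5 L mol⁻¹ s⁻¹)

| flask | substrate | reagent | time | remark |
|---|---|---|---|---|
| ochre | 18 mM (fed, over 2.00 min) | 27.0 mM | 2.0 min | all but substrate at the start; substrate goes in evenly over 2.00 min, the run ends at 2.0 min |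
| green | 18 mM | 27.0 mM | 2.0 min | everything together in a closed stirred flask, run for 2.0 min |
| amber | 18 mM | 27.0 mM |  | one stirred flow tank at steady state, fed with the mixture as stated, mean residence time 20.0 min |
| teal | 18 mM | 27.0 mM |  | a single well-mixed tank run continuously and read at steady state, 2.0 min in it on average |

- percent here means substrate units held: one side product counts as two
- a doubled species enters its step squared and goes two at a time
- the stated concentrations are those of everything mixed, before any reaction; amounts are the same in each set-up
- the feed brings no volume worth counting
- the share counts what is present at the end, not what went on to other products
- run time (ochre): 2.0 min

- the set-up with the highest share of first product in all that became first product or bis adduct or triple product or side product, at the outlet or at the end ("none" if the first two lie within 2 percentage points) (ochre / green / amber / teal / none)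
- share of first product in all that became first product or bis adduct or triple product or side product, at the outlet or at the end, ochre
- share of first product in all that became first product or bis adduct or triple product or side product, at the outlet or at the end, green
- share of first product in all that became first product or bis adduct or triple product or side product, at the outlet or at the end, amber
- share of first product in all that became first product or bis adduct or triple product or side product, at the outlet or at the end, teal

Call that ratio the break-even ratio: the value of c(first product)/c(reagent) at which substrate makes first product just as fast as it eats it 0.542. If the two constants were equal it would stand at 1, and substrate would simply pick its partner by concentration. Here it stands lower, so you lose first product sooner than that even case.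

Now hold green against teal, the flask that looks nearly the same: same charge, and 2.0 min in green against 2.0 min on average in teal. In teal, substrate lasts about 5.70 s against reagent at its starting level, much shorter than the 2.0 min it spends in the tank on average. So I neglect the substrate left at teal's outlet and run these two steps alone.

The tank then sits at one ratio of eaten to made, which equals c(first product)/c(reagent) divided by the break-even ratio. The balance of the charge puts that at 0.575, so my share for teal is 27.0%. That is a figure from these two steps, with the other steps left out.

In green the same ratio starts at nothing, since no first product stands at the start, whereas in teal the substrate arrives in a tank already at its running ratio. So I put green above teal, and my reckoning goes no further.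

The forecast names green as best and says “the all-at-once batch does best”. Its teal lies below my two-step figure.

| set-up | forecast | range |
|---|---|---|
| ochre | 23.5% | 20% to 27% |
| green | 29% | 26% to 32% |
| amber | 9.4% | 8% to 11.5% |
| teal | 20.5% | 18% to 23% |

The simulation gives green as best at 29.0%, above ochre at 24.9%, teal at 20.4% and amber at 9.39%. Teal's tank holds reagent at 10.7 mM. Times the break-even ratio, that gives 5.82 mM, the c(first product) at which teal's substrate would eat first product as fast as it makes it. Strike out substrate + first product in green, so that the break-even ratio goes with it, and green's share reads 86.8%.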